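Retrosynthetic cuts, in order: the six O–CH3 bonds that mask the phenols; the C5–vinyl bond of the stilbene arm (Heck); the C2–C3 bond of the dihydrofuran ring (carbene C–H insertion, with C2 in its kinetic cis form); the C3–aryl bond of the derived benzophenone (Grignard addition); the O1–CH2 bond (Williamson ether).
Forward: 5-bromosalicylaldehyde is O-benzylated, the 3,5-dimethoxyphenyl ring is added to the aldehyde, and the ketone hydrazone is closed to the dihydrofuran ring, the only ring made; the styryl arm is then attached at C5, C2 is equilibrated and the ethers are cleaved.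
Enabling feature: with the C2–C3 bond cut, C2 is an O–CH2–aryl carbon (benzylic and alpha to O1) lying 1,5 to the carbene carbon C3 along C3–C3a–C7a–O1–C2, so insertion can close only the five-membered ring; the C2 aryl ring carries an oxygen para to C2, so the C2–O1 bond can ionize reversibly.
Stereochemistry: C3 (S) is set by the chiral dirhodium catalyst in the insertion and is not touched again; C2 forms cis (R) and is inverted to S (trans) by acid equilibration under control of C3; the E alkene comes from the Heck reaction.

Key step: step 6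

Assumption: Rh2(S-PTAD)4, dirhodium tetrakis[(S)-(1-adamantyl)(N-phthalimido)acetate], is taken as the catalyst antipode that gives the 3S series; the sense of induction is to be confirmed on the insertion product, and if it is the opposite the R-configured catalyst is used with nothing else changed.

Step 1
Reactants: 1 3,4-dimethoxybenzyl alcohol
Product: 2 3,4-dimethoxybenzyl chloride
Conditions: SOCl2 (1.2 equiv), CH2Cl2, 0 °C to rt; evaporate, use crude at once
Reagents that add atoms: thionyl chloride, O=S(Cl)Cl
Why: Deoxychlorination of a benzylic alcohol through its chlorosulfite is fast for this electron-rich system, and the labile chloride is carried on at once because it self-alkylates on storage.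

Step 2
Reactants: 2 3,4-dimethoxybenzyl chloride; 3 5-bromosalicylaldehyde (5-bromo-2-hydroxybenzaldehyde)
Product: 4 5-bromo-2-[(3,4-dimethoxyphenyl)methoxy]benzaldehyde
Conditions: K2CO3, KI (cat.), DMF, 60 °C
Reagents that add atoms: none
Why: Williamson ether synthesis, in which the acidic salicylaldehyde phenol is deprotonated by carbonate and alkylated at oxygen by the reactive benzylic chloride under iodide catalysis while the aldehyde and the aryl bromide stay untouched.

Step 3
Reactants: 4 5-bromo-2-[(3,4-dimethoxyphenyl)methoxy]benzaldehyde; 5 1-bromo-3,5-dimethoxybenzene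
Product: 7 racemic [5-bromo-2-[(3,4-dimethoxyphenyl)methoxy]phenyl](3,5-dimethoxyphenyl)methanol, via 3,5-dimethoxyphenylmagnesium bromide 6 (not isolated)
Conditions: 5, Mg, I2 (cat.), THF, reflux; then 4, THF, −78 to 0 °C; aq NH4Cl
Reagents that add atoms: none
Why: Grignard 1,2-addition to the aldehyde, in which the aryl Grignard reagent does not exchange with the electron-rich aryl bromide of 4 at low temperature so that the C5 bromine is kept, and the new carbinol centre may stay racemic because the next step removes it.

Step 4
Reactants: 7 racemic diaryl carbinol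
Product: 8 [5-bromo-2-[(3,4-dimethoxyphenyl)methoxy]phenyl](3,5-dimethoxyphenyl)methanone
Conditions: MnO2 (activated, 10 equiv), CH2Cl2, rt
Reagents that add atoms: none
Why: Oxidation of a doubly benzylic secondary alcohol with activated MnO2 is selective and should leave the benzyl ether, the methyl ethers and the aryl bromide alone.

Step 5
Reactants: 8 diaryl ketone
Product: 9 hydrazone of ketone 8 (E/Z mixture about C=N, used as such)
Conditions: N2H4·H2O (10 equiv), AcOH (cat.), EtOH, 90 °C, sealed tube
Reagents that add atoms: hydrazine hydrate, NN.O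
Why: Acid-catalysed hydrazone condensation, driven by a large excess of hydrazine that also suppresses azine formation, and both geometric isomers lead to the same diazo compound.

Step 6
Reactants: 9 hydrazone of ketone 8
Product: 11 (2R,3S)-5-bromo-2-(3,4-dimethoxyphenyl)-3-(3,5-dimethoxyphenyl)-2,3-dihydro-1-benzofuran (2,3-cis), via diaryldiazomethane 10 (not isolated)
Conditions: MnO2 (8 equiv), CH2Cl2, 0 °C, filter through Celite; filtrate added slowly to Rh2(S-PTAD)4 (1 mol%), CH2Cl2, 0 °C
Reagents that add atoms: none
Why: MnO2 dehydrogenates the hydrazone to diaryldiazomethane 10, which loses N2 on the divalent-rhodium dimer to give a rhodium-bound donor/donor carbene at the future C3, and this carbene inserts into one C–H bond of the O–CH2–aryl group through a concerted, asynchronous transition state with hydride-shift character, forming the C2–C3 bond. The closest known reaction type is the enantioselective intramolecular 1,5-C–H insertion of diaryl rhodium carbenes, made from hydrazones, into benzylic ether C–H bonds to give cis-2,3-diaryl-2,3-dihydrobenzofurans. The dihydrofuran ring closes by C–C bond formation between the carbene carbon and the carbon five atoms along the tether (C3–C3a–C7a–O1–C2), a five-membered ring closure by C–H insertion. C3 is set as S by the chiral carboxylate ligands of the catalyst, which expose one face of the carbene to the C–H bond, and C2 is set as R (cis) by the compact insertion transition state, a kinetic preference that is not relied on because C2 is equilibrated in step 8. The step needs enantioselectivity at C3 and 1,5-site selectivity; the ortho ether tether puts only this CH2 within reach, the ether oxygen and the 3,4-dimethoxyphenyl ring make its C–H bonds hydridic, and the low electrophilicity of the donor/donor carbene should keep azine formation and dimerization behind the insertion.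

Step 7
Reactants: 11 (2R,3S)-cis bromide; 12 3,5-dimethoxystyrene
Product: 13 (2R,3S)-2-(3,4-dimethoxyphenyl)-3-(3,5-dimethoxyphenyl)-5-[(E)-2-(3,5-dimethoxyphenyl)ethenyl]-2,3-dihydro-1-benzofuran (2,3-cis)
Conditions: Pd(OAc)2 (5 mol%), [HP(t-Bu)3]BF4 (10 mol%), Cy2NMe, 1,4-dioxane, 100 °C
Reagents that add atoms: none
Why: Mizoroki–Heck reaction, in which zerovalent palladium carrying P(t-Bu)3 inserts into the electron-rich aryl C–Br bond, syn carbopalladation at the terminal carbon of the styrene and syn beta-hydride elimination give the E-stilbene, and the two ring stereocentres take no part.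

Step 8
Reactants: 13 cis hexamethyl ether
Product: 14 (2S,3S)-2-(3,4-dimethoxyphenyl)-3-(3,5-dimethoxyphenyl)-5-[(E)-2-(3,5-dimethoxyphenyl)ethenyl]-2,3-dihydro-1-benzofuran (2,3-trans)
Conditions: TFA (5 equiv), CH2Cl2 (0.01 M), −20 to 0 °C, dark; aq NaHCO3
Reagents that add atoms: none
Why: Acid-mediated cis-to-trans equilibration of a 2-(4-alkoxyaryl)-2,3-dihydrobenzofuran, in which protonation at O1 ionizes the C2–O1 bond to the 3,4-dimethoxybenzylic cation (an O-methylated para-quinone methide), the tethered phenol recloses the five-membered ring, and the more stable isomer with the two aryl groups on opposite faces accumulates, so that the untouched C3 (S) centre fixes C2 as S at a stage where the integrity of C3 can be followed by chiral HPLC.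

Step 9
Reactants: 14 trans hexamethyl ether
Product: 15 4-[(2S,3S)-3-(3,5-dihydroxyphenyl)-5-[(E)-2-(3,5-dihydroxyphenyl)ethenyl]-2,3-dihydro-1-benzofuran-2-yl]benzene-1,2-diol (target)
Conditions: BBr3 (15 equiv), CH2Cl2, −78 to 0 °C, argon, dark; ice-water quench, EtOAc extraction
Reagents that add atoms: none
Why: Lewis-acid cleavage of aryl methyl ethers (boron coordination at oxygen, bromide attack at methyl, hydrolysis of the aryl borates on work-up), run cold to spare the stilbene, and since C2 already has its thermodynamic trans arrangement any reversible C2–O1 opening through the para-quinone methide of the unmasked catechol ring should reclose to the same isomer.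

Compound list
1 | 3,4-dimethoxybenzyl alcohol | COc1ccc(CO)cc1OC | starting material
2 | 3,4-dimethoxybenzyl chloride | COc1ccc(CCl)cc1OC | intermediate
3 | 5-bromosalicylaldehyde (5-bromo-2-hydroxybenzaldehyde) | O=Cc1cc(Br)ccc1O | starting material
4 | 5-bromo-2-[(3,4-dimethoxyphenyl)methoxy]benzaldehyde | COc1ccc(COc2ccc(Br)cc2C=O)cc1OC | intermediate
5 | 1-bromo-3,5-dimethoxybenzene | COc1cc(Br)cc(OC)c1 | starting material
6 | 3,5-dimethoxyphenylmagnesium bromide (not isolated) | COc1cc([Mg]Br)cc(OC)c1 | intermediate
7 | racemic [5-bromo-2-[(3,4-dimethoxyphenyl)methoxy]phenyl](3,5-dimethoxyphenyl)methanol | COc1cc(OC)cc(c1)C(O)c1cc(Br)ccc1OCc1ccc(OC)c(OC)c1 | intermediate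
8 | [5-bromo-2-[(3,4-dimethoxyphenyl)methoxy]phenyl](3,5-dimethoxyphenyl)methanone | COc1cc(OC)cc(c1)C(=O)c1cc(Br)ccc1OCc1ccc(OC)c(OC)c1 | intermediate
9 | hydrazone of ketone 8 (E/Z mixture) | COc1cc(OC)cc(c1)C(=NN)c1cc(Br)ccc1OCc1ccc(OC)c(OC)c1 | intermediate
10 | 4-bromo-2-[diazo(3,5-dimethoxyphenyl)methyl]-1-[(3,4-dimethoxyphenyl)methoxy]benzene (not isolated) | COc1cc(OC)cc(c1)C(=[N+]=[N-])c1cc(Br)ccc1OCc1ccc(OC)c(OC)c1 | intermediate
11 | (2R,3S)-5-bromo-2-(3,4-dimethoxyphenyl)-3-(3,5-dimethoxyphenyl)-2,3-dihydro-1-benzofuran (cis) | Brc1ccc2c(c1)[C@H](c1cc(OC)cc(OC)c1)[C@H](c1ccc(OC)c(OC)c1)O2 | intermediate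
12 | 3,5-dimethoxystyrene | C=Cc1cc(OC)cc(OC)c1 | starting material
13 | (2R,3S)-2-(3,4-dimethoxyphenyl)-3-(3,5-dimethoxyphenyl)-5-[(E)-2-(3,5-dimethoxyphenyl)ethenyl]-2,3-dihydro-1-benzofuran (cis) | COc1cc(OC)cc(/C=C/c2ccc3c(c2)[C@H](c2cc(OC)cc(OC)c2)[C@H](c2ccc(OC)c(OC)c2)O3)c1 | intermediate
14 | (2S,3S)-2-(3,4-dimethoxyphenyl)-3-(3,5-dimethoxyphenyl)-5-[(E)-2-(3,5-dimethoxyphenyl)ethenyl]-2,3-dihydro-1-benzofuran (trans) | COc1cc(OC)cc(/C=C/c2ccc3c(c2)[C@H](c2cc(OC)cc(OC)c2)[C@@H](c2ccc(OC)c(OC)c2)O3)c1 | intermediate
15 | 4-[(2S,3S)-3-(3,5-dihydroxyphenyl)-5-[(E)-2-(3,5-dihydroxyphenyl)ethenyl]-2,3-dihydro-1-benzofuran-2-yl]benzene-1,2-diol | Oc1cc(O)cc(/C=C/c2ccc3c(c2)[C@H](c2cc(O)cc(O)c2)[C@@H](c2ccc(O)c(O)c2)O3)c1 | target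

Total step count: 9 steps.
Longest linear sequence: 9 steps, from alcohol 1 to target 15 (8 steps from aldehyde 3); compounds 5 and 12 are bought and enter directly.

Steps most likely to fail

Step 6. What may go wrong is that carbene transfer is not enantioselective enough at C3, or that the diazo compound is consumed by azine formation or reoxidation to the ketone before it inserts. The fallback forms the same C2–C3 bond by carbanion chemistry and secures the enantiomer by resolution. It sets out from ketone 8. Its benzylic ether CH2 is deprotonated with lithium 2,2,6,6-tetramethylpiperidide in THF at −78 °C, and the carbanion adds to the neighbouring diaryl ketone to give racemic 5-bromo-2-(3,4-dimethoxyphenyl)-3-(3,5-dimethoxyphenyl)-2,3-dihydro-1-benzofuran-3-ol F1. Ionic deoxygenation of this tertiary, doubly benzylic alcohol with Et3SiH and BF3·OEt2 at −78 °C, followed by a short TFA equilibration as in step 8, should give the racemic trans bromide F2. Preparative HPLC on a chiral stationary phase then separates the (2S,3S)-trans bromide F3. Heck coupling of this bromide with styrene 12 under the conditions of step 7 comes back to the route at compound 14.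

Step 9. What may go wrong is acid-driven loss of the stilbene (HBr addition, cationic oligomerization), and ring opening at C2–O1 followed by loss of the C3 proton, while six ethers are cleaved slowly. The fallback takes the ether cleavage ahead of the stilbene and changes the protecting group. It sets out from bromide 11, which with BBr3 in CH2Cl2 should lose its four methyl groups and equilibrate at C2 to give (2S,3S)-5-bromo-2-(3,4-dihydroxyphenyl)-3-(3,5-dihydroxyphenyl)-2,3-dihydro-1-benzofuran F4. Acetylation (Ac2O, pyridine) gives the tetraacetate F5. Heck coupling with the known 3,5-diacetoxystyrene F6 under the conditions of step 7 gives the hexaacetate of the target F7. Methanolysis with K2CO3 (cat.) in MeOH at 0 °C under argon returns to the route at compound 15.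

Step 8. What may go wrong is that the ring-opened benzylic cation loses the C3 proton (erosion of the C3 configuration, triarylethylene formation) or alkylates the electron-rich stilbene before it recloses. The fallback drops the separate equilibration and moves the C2 correction to the phenol stage. It sets out from cis compound 13, which is demethylated directly with BBr3 as in step 9. Whatever (2R,3S)-cis hexaphenol F8 remains is then equilibrated under much weaker acid (AcOH in aqueous MeCN, rt). This works because the free 4-hydroxyl of the catechol ring lets the C2–O1 bond open to a neutral para-quinone methide, which recloses anti to the C3 aryl group. The sequence comes back to the route at compound 15.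

Further compounds
F1 | step 6 | racemic 5-bromo-2-(3,4-dimethoxyphenyl)-3-(3,5-dimethoxyphenyl)-2,3-dihydro-1-benzofuran-3-ol (diastereomer mixture) | COc1cc(OC)cc(c1)C1(O)C(c2ccc(OC)c(OC)c2)Oc2ccc(Br)cc12
F2 | step 6 | racemic trans-5-bromo-2-(3,4-dimethoxyphenyl)-3-(3,5-dimethoxyphenyl)-2,3-dihydro-1-benzofuran (both enantiomers) | Brc1ccc2c(c1)[C@H](c1cc(OC)cc(OC)c1)[C@@H](c1ccc(OC)c(OC)c1)O2.Brc1ccc2c(c1)[C@@H](c1cc(OC)cc(OC)c1)[C@H](c1ccc(OC)c(OC)c1)O2
F3 | step 6 | (2S,3S)-5-bromo-2-(3,4-dimethoxyphenyl)-3-(3,5-dimethoxyphenyl)-2,3-dihydro-1-benzofuran (trans) | Brc1ccc2c(c1)[C@H](c1cc(OC)cc(OC)c1)[C@@H](c1ccc(OC)c(OC)c1)O2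
F4 | step 9 | (2S,3S)-5-bromo-2-(3,4-dihydroxyphenyl)-3-(3,5-dihydroxyphenyl)-2,3-dihydro-1-benzofuran (trans) | Brc1ccc2c(c1)[C@H](c1cc(O)cc(O)c1)[C@@H](c1ccc(O)c(O)c1)O2
F5 | step 9 | tetraacetate of F4 | Brc1ccc2c(c1)[C@H](c1cc(OC(C)=O)cc(OC(C)=O)c1)[C@@H](c1ccc(OC(C)=O)c(OC(C)=O)c1)O2
F6 | step 9 | 3,5-diacetoxystyrene | C=Cc1cc(OC(C)=O)cc(OC(C)=O)c1
F7 | step 9 | hexaacetate of target 15 | CC(=O)Oc1cc(OC(C)=O)cc(/C=C/c2ccc3c(c2)[C@H](c2cc(OC(C)=O)cc(OC(C)=O)c2)[C@@H](c2ccc(OC(C)=O)c(OC(C)=O)c2)O3)c1
F8 | step 8 | (2R,3S)-cis hexaphenol, C2 epimer of 15 | Oc1cc(O)cc(/C=C/c2ccc3c(c2)[C@H](c2cc(O)cc(O)c2)[C@H](c2ccc(O)c(O)c2)O3)c1
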